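# Proposed total synthesis of Ebenfuran V (23)

## Analysis of the target

Ebenfuran V (23) is a 2-arylbenzofuran without stereocenters: a furan ring (O1, C2, C3, C3a, C7a) is fused to a fully differentiated benzene ring A and joined at C2 to a 2,4-dihydroxyphenyl ring B. Ring A carries a hydroxyl at C4, a 3-hydroxy-3-methylbutyl chain at C5, a methoxy group at C6 and hydrogen only at C7; C3 bears a formyl group peri to the C4 hydroxyl. The sensitive groups are the aldehyde, three free phenols on electron-rich rings, and the tertiary alcohol. Under Lewis or strong Brønsted acid the tertiary alcohol ionises, and a free C4 oxygen would then capture the cation as a 2,2-dimethylchroman. The difficulty is positional, not stereochemical: the three oxygens of a phloroglucinol-type ring A must end as furan oxygen, free phenol and methyl ether, the alkyl chain must sit between two of them, and the C3 carbon must be placed without electrophilic substitution, for which C7 would compete. The C4 oxygen is therefore carried as a benzyl ether and not as a methyl ether, so that the last step is a neutral hydrogenolysis and no trihalide Lewis acid meets the tertiary alcohol. The strategy rests on C3: it carries a one-carbon acyl substituent and lies between C3a and the aryl-bearing C2. C3 can thus be the α-carbon of a ring A arylacetate and C2 the carbonyl carbon of a ring B benzoate held on the C7a oxygen, and the furan is closed at the C2–C3 bond by acyl transfer.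

## Retrosynthetic reasoning

**23 from 22.** The three O–benzyl bonds are cut last. Benzyl is chosen for all three phenols because its removal is neutral; an ether at C4 that needed a Lewis acid for cleavage would expose the tertiary alcohol to ionisation and chroman closure. The forward step has to cleave aryl benzyl ethers faster than it reduces a conjugated, hydrogen-bonded formyl group.

**22 from 20 through 21.** No skeletal bond is cut; the C3 formyl group is taken back to the methyl ester of 20 (reduction to the furylmethanol 21, then re-oxidation). The ester is the form in which C3 can act as an enolate carbon in the ring-forming step.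

**20 from 17.** The C2–C3 bond of the furan is cut. This places O1 and C3 on adjacent ring A carbons from the start and brings the C3 carbon in with its carboxyl, so no later substitution at C3 in competition with C7 is needed. The precursor 17 is an aryl benzoate whose ortho CH2CO2Me group is the only enolisable position. The forward reaction has to move the aroyl group from oxygen to carbon and then close and dehydrate the five-membered ring, through 18 and 19.

**17 from 12 and 15.** The ester C–O bond between the ring A phenol and the ring B acid is cut; the acid is activated as its chloride 16. The disconnection is convergent and falls on the weakest bond of 17. The forward acylation has to take the phenol and leave the tertiary alcohol.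

**15 from 13.** The two benzyl ethers of ring B are cut back to the dihydroxy acid 13. Exhaustive benzylation gives the benzyl ester 14, whose ester group is then hydrolysed.

**12 from 11.** The phenol that becomes O1 is uncovered from a methoxymethyl ether. This temporary group is what distinguishes the two oxygens flanking the acetate carbon: one stays masked while the other, next to the side chain, receives its permanent benzyl group.

**11 from 8 and 9.** The bond between the ring carbon that becomes C5 and the first CH2 of the side chain is cut. A cross-coupling of aryl iodide 8 with the alkylborane 10 derived from alkene 9 delivers the complete chain, tertiary alcohol included, in one step and without organometallics that would attack the ester.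

**8 from 4 through 6 and 7.** The aryl–CH2 bond of the acetate is traced back to the aryl–C(=O) bond of an acetyl group, by a one-carbon 1,2-aryl shift of diazo ketone 6 through ketene 7. The gain is that ring A can start as an acetophenone, whose carbonyl directs the first three steps by hydrogen bonding.

**4 from 1 through 2 and 3.** The O–benzyl bond, the C–I bond and the O–methoxymethyl bond are cut in that order. Acetophenone 1 is symmetric, so either hydroxyl can take the temporary ether (2). The hydroxyl that remains is chelated to the acetyl group and directs iodine to its ortho position (3), and is then benzylated (4). This sequence fixes that the iodine, and later the chain, lies next to the benzylated oxygen (future C4–O), and that the unsubstituted ring position lies next to the masked oxygen (future O1).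

## Alternatives that were turned down

**Alternative 1:** Ring B is disconnected at C1'–C6' and C2'–C3' and built as a six-membered carbocycle on a finished benzofuran. In the forward direction the benzofuran-2-ylacetate A1 would undergo methoxide-promoted Michael addition to the enone A2, and Claisen closure of the resulting keto ester would give the cyclohexane-1,3-dione A3, to be dehydrogenated to the resorcinol.
- For it: the 1,3-oxygen pattern of ring B arises from the annulation itself, ring B needs no protecting groups, and no hydrogenolysis is needed at the end. On these points it is stronger than the chosen route.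
- Against it: A1 already contains the whole 2,3-disubstituted furan with a masked formyl group at C3, so the main problem of the target is pushed back into the synthesis of A1 and not solved. The dione must then be oxidised to an arene in the presence of an electron-rich benzofuran, an acetal and a tertiary alcohol. A3 carries two methyl ethers on ring A, so a selective cleavage at C4 next to the tertiary alcohol would still be required.
- Comparison: the chosen route buys ring B as an intact aromatic acid (13) and uses its key step to make the heterocycle, at the cost of benzyl protection.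

**Alternative 2:** Ring A is disconnected at four bonds (C7–C7a, C6–C7, C4–C5, C3a–C4) and grown on a furan by benzannulation. In the forward direction irradiation of the furyl diazo ketone A4 would trigger a Wolff shift to a furylketene, which adds to the alkynyl ether A5. The cyclobutenone opens to a dienylketene that closes onto the furan β-carbon and tautomerises to the phenol A6.
- For it: it is highly convergent, forms four bonds at once, and delivers the C4 hydroxyl free and already distinct from the C6 methyl ether. Here it is clearly stronger than the chosen route, which needs a temporary ether and a directed iodination to tell these oxygens apart.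
- Against it: A4 is a trisubstituted furan bearing an aryl group, a dioxolane and a diazo ketone, and A5 is an acid-labile 1-alkoxyalkyne; each needs a multi-step synthesis of its own. The photochemical cascade must run in the presence of an electron-rich 2-arylfuran and benzyl ethers, and the electrocyclisation must engage a furan β-position.
- Comparison: the chosen route offers ground-state, scalable reactions from three simple building blocks and a key step that only requires deprotonation of one CH2 group.

**Alternative 3:** The biaryl bond C2–C1' is disconnected and made intramolecular by an ester bridge. In the forward direction the bromoaryl ester A7 would undergo palladium-catalysed direct arylation (Pd(OAc)2, PCy3, K2CO3) at the benzofuran C2–H to close the six-membered lactone of the coumestan A8, which is then opened reductively.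
- For it: C2–H is the most reactive C–H bond of a benzofuran-3-carboxylate, the tether removes any regiochemical doubt on ring B, and the 2'-oxygen needs no protecting group. Partial reduction of the lactone would reach the aldehyde oxidation level directly, which is better redox economy than the reduction and re-oxidation of the chosen route.
- Against it: A7 requires a 2-unsubstituted benzofuran-3-carboxylic acid of ring A, so the furan still has to be built in separate steps. An aryl ester must survive carbonate and heat. The lactone reduction must stop at the lactol stage. A8 again has two methyl ethers on ring A, and cleaving the peri C4 ether would call for a Lewis acid that the tertiary alcohol does not tolerate.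
- Comparison: the chosen route forms the C2–C3 bond and the furan in one operation from an ester that is assembled by simple acylation, and it differentiates the C4 oxygen as a benzyl ether from the third step onward.

Key step: step 11

## Route

Assumption: 1, 9 and 13 are taken as purchased; the two hydroxyl groups of 1 are equivalent, so step 1 gives the same compound 2 whichever of them reacts.

Step 1
Reactants: 1 2',6'-dihydroxy-4'-methoxyacetophenone
Product: 2 1-[2-hydroxy-4-methoxy-6-(methoxymethoxy)phenyl]ethan-1-one
Conditions: MOMCl (1.1 equiv), i-Pr2NEt, CH2Cl2, 0 °C to rt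
Reagents that add atoms: chloromethyl methyl ether, COCCl
Why: Base-mediated O-alkylation to the methoxymethyl ether; once one hydroxyl has reacted, the other is held in a six-membered hydrogen bond to the acetyl oxygen and is much less nucleophilic, so the reaction should stop at the mono-ether.

Step 2
Reactants: 2 mono-methoxymethyl ether
Product: 3 1-[2-hydroxy-3-iodo-4-methoxy-6-(methoxymethoxy)phenyl]ethan-1-one
Conditions: NIS (1.05 equiv), DMF, 0 °C to rt, dark
Reagents that add atoms: N-iodosuccinimide, O=C1CCC(=O)N1I
Why: Electrophilic aromatic iodination; the free chelated hydroxyl directs ortho, as is known for 2-hydroxy-4,6-dialkoxyacetophenones, and the position between hydroxyl and methoxy is less hindered than the one flanked by two ether groups; the neutral medium spares the acetal-type ether.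

Step 3
Reactants: 3 iodophenol
Product: 4 1-[2-(benzyloxy)-3-iodo-4-methoxy-6-(methoxymethoxy)phenyl]ethan-1-one
Conditions: BnBr, K2CO3, n-Bu4NI (cat.), DMF, 60 °C
Reagents that add atoms: benzyl bromide, BrCc1ccccc1
Why: Williamson ether synthesis; warm DMF with carbonate breaks the hydrogen bond of the chelated phenol, and the benzyl group lands on the oxygen next to iodine, the future C4 oxygen.

Step 4
Reactants: 4 benzyl ether aryl iodide
Product: 6 1-[2-(benzyloxy)-3-iodo-4-methoxy-6-(methoxymethoxy)phenyl]-2-diazoethan-1-one, via trifluoroacetyl diketone 5 (not isolated)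
Conditions: LiN(SiMe3)2, THF, −78 °C; CF3CO2CH2CF3; then MsN3, Et3N, H2O, MeCN, rt
Reagents that add atoms: methanesulfonyl azide, CS(=O)(=O)N=[N+]=[N-]; 2,2,2-trifluoroethyl trifluoroacetate, O=C(OCC(F)(F)F)C(F)(F)F (its trifluoroacetyl group is present only in intermediate 5)
Why: Detrifluoroacetylative diazo transfer (Danheiser procedure): the methyl ketone enolate is trifluoroacetylated to the activated diketone 5, which accepts the diazo group from the sulfonyl azide and loses the trifluoroacetyl group as the sulfonamide; the aryl iodide and both ethers are inert to the hindered amide base at −78 °C.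

Step 5
Reactants: 6 diazo ketone
Product: 8 methyl 2-[2-(benzyloxy)-3-iodo-4-methoxy-6-(methoxymethoxy)phenyl]acetate, via aryl ketene 7 (not isolated)
Conditions: PhCO2Ag (0.1 equiv), Et3N, MeOH–THF, rt to 45 °C, dark
Reagents that add atoms: methanol, CO
Why: Wolff rearrangement as in an Arndt–Eistert homologation: loss of N2 with 1,2-shift of the electron-rich aryl group gives ketene 7, which methanol traps as the methyl arylacetate; the acetyl group that directed steps 1 to 3 becomes the C3–carboxyl unit.

Step 6
Reactants: 8 iodo arylacetate; 9 2-methylbut-3-en-2-ol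
Product: 11 methyl 2-[2-(benzyloxy)-3-(3-hydroxy-3-methylbutyl)-4-methoxy-6-(methoxymethoxy)phenyl]acetate, via B-alkyl borane 10 (not isolated)
Conditions: 9, 9-BBN, THF, 0 °C to rt; then 8, PdCl2(dppf) (5 mol%), K3PO4 (aq), DMF, 60 °C
Reagents that add atoms: 9-borabicyclo[3.3.1]nonane, B1C2CCCC1CCC2 (its boron and ring carbons are present only in intermediate 10)
Why: B-alkyl Suzuki–Miyaura coupling: anti-Markovnikov hydroboration of the monosubstituted alkene gives the primary alkylborane 10, which transmetalates under aqueous phosphate and couples with the aryl iodide; the tertiary hydroxyl reacts with the borane only slowly and the methyl ester tolerates the mild base.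

Step 7
Reactants: 11 methoxymethyl ether
Product: 12 methyl 2-[2-(benzyloxy)-6-hydroxy-3-(3-hydroxy-3-methylbutyl)-4-methoxyphenyl]acetate
Conditions: HCl (from AcCl, 0.5 equiv), MeOH, 0 °C to rt; NaHCO3 before concentration
Reagents that add atoms: none
Why: Acid-catalysed acetal exchange: aryl methoxymethyl ethers are cleaved by dilute methanolic HCl at room temperature, where benzyl ethers, the methyl ester and the tertiary alcohol should persist; methanol as solvent keeps the product as the open hydroxy ester and not as the lactone.

Step 8
Reactants: 13 2,4-dihydroxybenzoic acid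
Product: 14 benzyl 2,4-bis(benzyloxy)benzoate
Conditions: BnBr (3.5 equiv), K2CO3, DMF, 70 °C
Reagents that add atoms: benzyl bromide, BrCc1ccccc1
Why: Exhaustive Williamson benzylation of the carboxylate and of both phenols; heating is needed for the chelated ortho hydroxyl.

Step 9
Reactants: 14 benzyl ester
Product: 15 2,4-bis(benzyloxy)benzoic acid
Conditions: KOH, MeOH–THF–H2O, 60 °C; then aq HCl
Reagents that add atoms: potassium hydroxide, [K+].[OH-]
Why: Saponification of the benzyl ester by acyl–oxygen cleavage; aryl benzyl ethers are stable to hydroxide.

Step 10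
Reactants: 12 ring A phenol; 15 ring B acid
Product: 17 methyl 2-[2-(benzyloxy)-6-[2,4-bis(benzyloxy)benzoyloxy]-3-(3-hydroxy-3-methylbutyl)-4-methoxyphenyl]acetate, via acid chloride 16 (not isolated)
Conditions: 15, (COCl)2, DMF (cat.), CH2Cl2, 0 °C to rt, evaporate; then 12, Et3N, DMAP (0.1 equiv), CH2Cl2, 0 °C to rt
Reagents that add atoms: oxalyl chloride, O=C(Cl)C(=O)Cl (its chlorine is present only in intermediate 16)
Why: Acid chloride formation followed by DMAP-catalysed O-acylation of the phenol; with one equivalent of 16 at 0 °C the phenol should react far faster than the hindered tertiary alcohol, which stays free.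

Step 11
Reactants: 17 aroyloxy arylacetate
Product: 20 methyl 4-(benzyloxy)-2-[2,4-bis(benzyloxy)phenyl]-5-(3-hydroxy-3-methylbutyl)-6-methoxy-1-benzofuran-3-carboxylate, via keto ester phenol 18 (not isolated), via cyclic hemiketal 19 (not isolated)
Conditions: LiN(SiMe3)2 (3.5 equiv), THF (0.02 M), −78 to 0 °C; aq HCl quench; then p-TsOH·H2O (0.2 equiv), toluene, 50 °C
Reagents that add atoms: none
Why: The base first takes the tertiary O–H and then the only acidic C–H, the benzylic methylene α to the methyl ester; the ester enolate (C3) adds to the carbonyl carbon of the neighbouring aryl ester (C2) in a 5-exo-trig closure that forms the C2–C3 bond. The cyclic tetrahedral alkoxide may open to the keto phenoxide, and a further equivalent of base stores the product as the doubly stabilised enolate of 18, which makes the O-to-C acyl shift irreversible. The closest known reaction type is the Baker–Venkataraman acyl migration in its ester-enolate form (intramolecular Claisen condensation of 2-aroyloxyarylacetates), followed by acid cyclodehydration to 2-arylbenzofuran-3-carboxylates. On acidification the C7a phenol adds back to the aryl ketone (5-exo-trig) to give hemiketal 19, and catalytic p-TsOH removes water because the product is an aromatic, donor–acceptor-stabilised furan. The stereocenters of 18 and 19 form without control and are erased in the dehydration, so none has to be set. The step needs C-acylation within one molecule and not between two; the five-membered transition state, low temperature and dilution secure this, since the CH2 group is the only enolisable position and the aroyl group is the only ester within reach. It also needs closure of the phenol onto the ketone and not onto the methyl ester; the ketone is the stronger electrophile and only its adduct can aromatise. The benzyl group on the C4 oxygen leaves the C7a oxygen as the only phenol able to close the ring and keeps chroman formation from the side chain out of reach under the mild acid used.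

Step 12
Reactants: 20 benzofuran-3-carboxylate
Product: 21 4-[4-(benzyloxy)-2-[2,4-bis(benzyloxy)phenyl]-3-(hydroxymethyl)-6-methoxy-1-benzofuran-5-yl]-2-methylbutan-2-ol
Conditions: i-Bu2AlH (4 equiv), CH2Cl2, −78 to 0 °C; Rochelle salt work-up
Reagents that add atoms: none
Why: Hydride reduction of the vinylogous carbonate ester to the primary alcohol; the excess allows for the alkoxide of the tertiary alcohol, benzyl ethers and the furan are inert, and the neutral work-up protects the acid-sensitive furylmethanol, which is used at once.

Step 13
Reactants: 21 furylmethanol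
Product: 22 4-(benzyloxy)-2-[2,4-bis(benzyloxy)phenyl]-5-(3-hydroxy-3-methylbutyl)-6-methoxy-1-benzofuran-3-carbaldehyde
Conditions: MnO2 (activated, 15 equiv), CH2Cl2, rt
Reagents that add atoms: none
Why: MnO2 oxidation of a heterobenzylic alcohol; it is selective for the activated primary carbinol, and the tertiary alcohol cannot be oxidised.

Step 14
Reactants: 22 tri-O-benzyl aldehyde
Product: 23 2-(2,4-dihydroxyphenyl)-4-hydroxy-5-(3-hydroxy-3-methylbutyl)-6-methoxy-1-benzofuran-3-carbaldehyde (Ebenfuran V)
Conditions: H2 (1 atm), Pd/C (10 wt%), EtOAc, rt, stopped when three equivalents of H2 are taken up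
Reagents that add atoms: none
Why: Catalytic hydrogenolysis of three aryl benzyl ethers under neutral conditions; the conjugated, hydrogen-bonded formyl group should be reduced much more slowly than the O–benzyl bonds are cleaved, and no acid is present that could ionise the tertiary alcohol beside the freed C4 phenol.

## Compound list

1 | 2',6'-dihydroxy-4'-methoxyacetophenone | CC(=O)c1c(O)cc(OC)cc1O | starting material
2 | 1-[2-hydroxy-4-methoxy-6-(methoxymethoxy)phenyl]ethan-1-one | CC(=O)c1c(O)cc(OC)cc1OCOC | intermediate
3 | 1-[2-hydroxy-3-iodo-4-methoxy-6-(methoxymethoxy)phenyl]ethan-1-one | CC(=O)c1c(O)c(I)c(OC)cc1OCOC | intermediate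
4 | 1-[2-(benzyloxy)-3-iodo-4-methoxy-6-(methoxymethoxy)phenyl]ethan-1-one | CC(=O)c1c(OCc2ccccc2)c(I)c(OC)cc1OCOC | intermediate
5 | 1-[2-(benzyloxy)-3-iodo-4-methoxy-6-(methoxymethoxy)phenyl]-4,4,4-trifluorobutane-1,3-dione (not isolated) | O=C(CC(=O)C(F)(F)F)c1c(OCc2ccccc2)c(I)c(OC)cc1OCOC | intermediate
6 | 1-[2-(benzyloxy)-3-iodo-4-methoxy-6-(methoxymethoxy)phenyl]-2-diazoethan-1-one | [N-]=[N+]=CC(=O)c1c(OCc2ccccc2)c(I)c(OC)cc1OCOC | intermediate
7 | 2-[2-(benzyloxy)-3-iodo-4-methoxy-6-(methoxymethoxy)phenyl]ethen-1-one (aryl ketene, not isolated) | O=C=Cc1c(OCc2ccccc2)c(I)c(OC)cc1OCOC | intermediate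
8 | methyl 2-[2-(benzyloxy)-3-iodo-4-methoxy-6-(methoxymethoxy)phenyl]acetate | COC(=O)Cc1c(OCc2ccccc2)c(I)c(OC)cc1OCOC | intermediate
9 | 2-methylbut-3-en-2-ol | C=CC(C)(C)O | starting material
10 | 4-(9-borabicyclo[3.3.1]nonan-9-yl)-2-methylbutan-2-ol (not isolated) | CC(C)(O)CCB1C2CCCC1CCC2 | intermediate
11 | methyl 2-[2-(benzyloxy)-3-(3-hydroxy-3-methylbutyl)-4-methoxy-6-(methoxymethoxy)phenyl]acetate | COC(=O)Cc1c(OCc2ccccc2)c(CCC(C)(C)O)c(OC)cc1OCOC | intermediate
12 | methyl 2-[2-(benzyloxy)-6-hydroxy-3-(3-hydroxy-3-methylbutyl)-4-methoxyphenyl]acetate | COC(=O)Cc1c(OCc2ccccc2)c(CCC(C)(C)O)c(OC)cc1O | intermediate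
13 | 2,4-dihydroxybenzoic acid | OC(=O)c1ccc(O)cc1O | starting material
14 | benzyl 2,4-bis(benzyloxy)benzoate | O=C(OCc1ccccc1)c1ccc(OCc2ccccc2)cc1OCc1ccccc1 | intermediate
15 | 2,4-bis(benzyloxy)benzoic acid | OC(=O)c1ccc(OCc2ccccc2)cc1OCc1ccccc1 | intermediate
16 | 2,4-bis(benzyloxy)benzoyl chloride (not isolated) | ClC(=O)c1ccc(OCc2ccccc2)cc1OCc1ccccc1 | intermediate
17 | methyl 2-[2-(benzyloxy)-6-[2,4-bis(benzyloxy)benzoyloxy]-3-(3-hydroxy-3-methylbutyl)-4-methoxyphenyl]acetate | COC(=O)Cc1c(OCc2ccccc2)c(CCC(C)(C)O)c(OC)cc1OC(=O)c1ccc(OCc2ccccc2)cc1OCc1ccccc1 | intermediate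
18 | methyl 2-[2-(benzyloxy)-6-hydroxy-3-(3-hydroxy-3-methylbutyl)-4-methoxyphenyl]-3-[2,4-bis(benzyloxy)phenyl]-3-oxopropanoate (racemic, enolisable, not isolated) | COC(=O)C(C(=O)c1ccc(OCc2ccccc2)cc1OCc1ccccc1)c1c(OCc2ccccc2)c(CCC(C)(C)O)c(OC)cc1O | intermediate
19 | methyl 4-(benzyloxy)-2-[2,4-bis(benzyloxy)phenyl]-2-hydroxy-5-(3-hydroxy-3-methylbutyl)-6-methoxy-2,3-dihydro-1-benzofuran-3-carboxylate (mixture of racemic diastereomers, not isolated) | COC(=O)C1c2c(OCc3ccccc3)c(CCC(C)(C)O)c(OC)cc2OC1(O)c1ccc(OCc2ccccc2)cc1OCc1ccccc1 | intermediate
20 | methyl 4-(benzyloxy)-2-[2,4-bis(benzyloxy)phenyl]-5-(3-hydroxy-3-methylbutyl)-6-methoxy-1-benzofuran-3-carboxylate | COC(=O)c1c(-c2ccc(OCc3ccccc3)cc2OCc2ccccc2)oc2cc(OC)c(CCC(C)(C)O)c(OCc3ccccc3)c12 | intermediate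
21 | 4-[4-(benzyloxy)-2-[2,4-bis(benzyloxy)phenyl]-3-(hydroxymethyl)-6-methoxy-1-benzofuran-5-yl]-2-methylbutan-2-ol | OCc1c(-c2ccc(OCc3ccccc3)cc2OCc2ccccc2)oc2cc(OC)c(CCC(C)(C)O)c(OCc3ccccc3)c12 | intermediate
22 | 4-(benzyloxy)-2-[2,4-bis(benzyloxy)phenyl]-5-(3-hydroxy-3-methylbutyl)-6-methoxy-1-benzofuran-3-carbaldehyde | O=Cc1c(-c2ccc(OCc3ccccc3)cc2OCc2ccccc2)oc2cc(OC)c(CCC(C)(C)O)c(OCc3ccccc3)c12 | intermediate
23 | 2-(2,4-dihydroxyphenyl)-4-hydroxy-5-(3-hydroxy-3-methylbutyl)-6-methoxy-1-benzofuran-3-carbaldehyde (Ebenfuran V) | COc1cc2oc(-c3ccc(O)cc3O)c(C=O)c2c(O)c1CCC(C)(C)O | target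

## Step count and least certain steps

Total step count: 14. Longest linear sequence: 12 steps (steps 1 to 7, then 10 to 14); steps 8 and 9 form the ring B branch.

**Step 11 (key step).**
- What may go wrong: the aryl ester may be cleaved, or the acyl group transferred between molecules, by the lithium alkoxide of the tertiary alcohol or by adventitious hydroxide, which returns the phenol. After the acyl shift the phenoxide may close onto the methyl ester with loss of methoxide instead of onto the ketone. The acid used for dehydration may also dehydrate the tertiary alcohol if it is too strong or too hot.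
- Fallback: the same C2–C3 bond is made between two molecules. Setting out from 11 and the benzyl ester 14, the ester enolate of 11 (excess LiN(SiMe3)2, THF, −78 to 0 °C) is condensed with 14 in a crossed Claisen reaction to give methyl 2-[2-(benzyloxy)-3-(3-hydroxy-3-methylbutyl)-4-methoxy-6-(methoxymethoxy)phenyl]-3-[2,4-bis(benzyloxy)phenyl]-3-oxopropanoate F1. Methanolic HCl then removes the methoxymethyl group, and the freed phenol should cyclise and dehydrate through 18 and 19, so that the route is rejoined at 20.

**Step 5 (Wolff rearrangement).**
- What may go wrong: the metal carbenoid may be captured by the lone pair of the ortho benzyloxy or methoxymethoxy oxygen (oxonium ylide formation and closure to a five-membered ketone), or may insert into the O–H bond of methanol without aryl migration.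
- Fallback: a Willgerodt–Kindler rearrangement replaces steps 4 and 5. Setting out from 4, sulfur and morpholine at about 130 °C should give 2-[2-(benzyloxy)-3-iodo-4-methoxy-6-(methoxymethoxy)phenyl]-1-(morpholin-4-yl)ethane-1-thione F2. KOH in aqueous ethanol hydrolyses it to 2-[2-(benzyloxy)-3-iodo-4-methoxy-6-(methoxymethoxy)phenyl]acetic acid F3, and methylation of the carboxylate (MeI, K2CO3, DMF) returns to the route at 8.

**Step 6 (B-alkyl Suzuki–Miyaura coupling).**
- What may go wrong: oxidative addition and transmetalation are slow at an aryl iodide flanked by two ether groups, so protodeiodination and β-hydride elimination of the alkylpalladium intermediate can compete; the aqueous base may partly saponify the methyl ester.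
- Fallback: Sonogashira coupling followed by saturation. Setting out from 8, coupling with 2-methylbut-3-yn-2-ol (PdCl2(PPh3)2, CuI, Et3N, 60 °C) should give methyl 2-[2-(benzyloxy)-3-(3-hydroxy-3-methylbut-1-yn-1-yl)-4-methoxy-6-(methoxymethoxy)phenyl]acetate F4. Hydrogenation of the alkyne over PtO2 in EtOAc, a catalyst that cleaves aryl benzyl ethers only slowly, returns to the route at 11.

**Step 2 (iodination).**
- What may go wrong: iodine may enter para to the hydroxyl, between the methoxy and methoxymethoxy groups, because both open positions are activated by all three oxygens; a second iodination may follow.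
- Fallback: symmetry fixes the position of iodine. Setting out from 1, mono-iodination (NIS, DMF, 0 °C) can give only one regioisomer, 1-(2,6-dihydroxy-3-iodo-4-methoxyphenyl)ethan-1-one F5, because both open ring positions of 1 are equivalent. The methoxymethyl group is then placed on the hydroxyl remote from iodine, which is flanked by hydrogen and is the less hindered one (MOMCl, i-Pr2NEt, CH2Cl2, 0 °C), and the route is rejoined at 3.

**Step 14 (hydrogenolysis).**
- What may go wrong: once the benzyl ethers are gone the formyl group may be reduced further to hydroxymethyl and on to methyl, or the hindered C4 benzyl ether may be cleaved incompletely.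
- Fallback: benzyl is exchanged for silyl before the aldehyde exists. Setting out from 20, hydrogenolysis (H2, Pd/C, EtOAc) at the ester stage gives methyl 2-(2,4-dihydroxyphenyl)-4-hydroxy-5-(3-hydroxy-3-methylbutyl)-6-methoxy-1-benzofuran-3-carboxylate F6. Silylation of the three phenols (TBSCl, imidazole, DMF) gives the tris(tert-butyldimethylsilyl) ether F7, i-Bu2AlH reduction gives the furylmethanol F8, and MnO2 gives the aldehyde F9. Fluoride buffered with acetic acid (Bu4NF, AcOH, THF, 0 °C) then frees the phenols, and the route ends at 23.

## Further compounds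

F1 | step 11 | methyl 2-[2-(benzyloxy)-3-(3-hydroxy-3-methylbutyl)-4-methoxy-6-(methoxymethoxy)phenyl]-3-[2,4-bis(benzyloxy)phenyl]-3-oxopropanoate (racemic) | COC(=O)C(C(=O)c1ccc(OCc2ccccc2)cc1OCc1ccccc1)c1c(OCc2ccccc2)c(CCC(C)(C)O)c(OC)cc1OCOC
F2 | step 5 | 2-[2-(benzyloxy)-3-iodo-4-methoxy-6-(methoxymethoxy)phenyl]-1-(morpholin-4-yl)ethane-1-thione | S=C(Cc1c(OCc2ccccc2)c(I)c(OC)cc1OCOC)N1CCOCC1
F3 | step 5 | 2-[2-(benzyloxy)-3-iodo-4-methoxy-6-(methoxymethoxy)phenyl]acetic acid | OC(=O)Cc1c(OCc2ccccc2)c(I)c(OC)cc1OCOC
F4 | step 6 | methyl 2-[2-(benzyloxy)-3-(3-hydroxy-3-methylbut-1-yn-1-yl)-4-methoxy-6-(methoxymethoxy)phenyl]acetate | COC(=O)Cc1c(OCc2ccccc2)c(C#CC(C)(C)O)c(OC)cc1OCOC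
F5 | step 2 | 1-(2,6-dihydroxy-3-iodo-4-methoxyphenyl)ethan-1-one | CC(=O)c1c(O)cc(OC)c(I)c1O
F6 | step 14 | methyl 2-(2,4-dihydroxyphenyl)-4-hydroxy-5-(3-hydroxy-3-methylbutyl)-6-methoxy-1-benzofuran-3-carboxylate | COC(=O)c1c(-c2ccc(O)cc2O)oc2cc(OC)c(CCC(C)(C)O)c(O)c12
F7 | step 14 | methyl 4-[(tert-butyldimethylsilyl)oxy]-2-{2,4-bis[(tert-butyldimethylsilyl)oxy]phenyl}-5-(3-hydroxy-3-methylbutyl)-6-methoxy-1-benzofuran-3-carboxylate | COC(=O)c1c(-c2ccc(O[Si](C)(C)C(C)(C)C)cc2O[Si](C)(C)C(C)(C)C)oc2cc(OC)c(CCC(C)(C)O)c(O[Si](C)(C)C(C)(C)C)c12
F8 | step 14 | 4-[4-[(tert-butyldimethylsilyl)oxy]-2-{2,4-bis[(tert-butyldimethylsilyl)oxy]phenyl}-3-(hydroxymethyl)-6-methoxy-1-benzofuran-5-yl]-2-methylbutan-2-ol | OCc1c(-c2ccc(O[Si](C)(C)C(C)(C)C)cc2O[Si](C)(C)C(C)(C)C)oc2cc(OC)c(CCC(C)(C)O)c(O[Si](C)(C)C(C)(C)C)c12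
F9 | step 14 | 4-[(tert-butyldimethylsilyl)oxy]-2-{2,4-bis[(tert-butyldimethylsilyl)oxy]phenyl}-5-(3-hydroxy-3-methylbutyl)-6-methoxy-1-benzofuran-3-carbaldehyde | O=Cc1c(-c2ccc(O[Si](C)(C)C(C)(C)C)cc2O[Si](C)(C)C(C)(C)C)oc2cc(OC)c(CCC(C)(C)O)c(O[Si](C)(C)C(C)(C)C)c12
A1 | alternative 1 | methyl 2-[3-(dimethoxymethyl)-5-(3-hydroxy-3-methylbutyl)-4,6-dimethoxy-1-benzofuran-2-yl]acetate | COC(=O)Cc1oc2cc(OC)c(CCC(C)(C)O)c(OC)c2c1C(OC)OC
A2 | alternative 1 | but-3-en-2-one | CC(=O)C=C
A3 | alternative 1 | 4-[3-(dimethoxymethyl)-5-(3-hydroxy-3-methylbutyl)-4,6-dimethoxy-1-benzofuran-2-yl]cyclohexane-1,3-dione (racemic, enolisable) | COc1cc2oc(C3CCC(=O)CC3=O)c(C(OC)OC)c2c(OC)c1CCC(C)(C)O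
A4 | alternative 2 | 1-[5-[2,4-bis(benzyloxy)phenyl]-4-(1,3-dioxolan-2-yl)furan-2-yl]-2-diazoethan-1-one | [N-]=[N+]=CC(=O)c1cc(C2OCCO2)c(-c2ccc(OCc3ccccc3)cc2OCc2ccccc2)o1
A5 | alternative 2 | triethyl[(5-methoxy-2-methylpent-4-yn-2-yl)oxy]silane | COC#CCCC(C)(C)O[Si](CC)(CC)CC
A6 | alternative 2 | 2-[2,4-bis(benzyloxy)phenyl]-3-(1,3-dioxolan-2-yl)-6-methoxy-5-[3-methyl-3-(triethylsilyloxy)butyl]-1-benzofuran-4-ol | COc1cc2oc(-c3ccc(OCc4ccccc4)cc3OCc3ccccc3)c(C3OCCO3)c2c(O)c1CCC(C)(C)O[Si](CC)(CC)CC
A7 | alternative 3 | 5-(benzyloxy)-2-bromophenyl 5-(3-hydroxy-3-methylbutyl)-4,6-dimethoxy-1-benzofuran-3-carboxylate | COc1cc2occ(C(=O)Oc3cc(OCc4ccccc4)ccc3Br)c2c(OC)c1CCC(C)(C)O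
A8 | alternative 3 | 3-(benzyloxy)-8-(3-hydroxy-3-methylbutyl)-7,9-dimethoxy-6H-[1]benzofuro[3,2-c]chromen-6-one | COc1cc2oc3-c4ccc(OCc5ccccc5)cc4OC(=O)c3c2c(OC)c1CCC(C)(C)O
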